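**Plan**

1. Cuts: the CH2 bridge at C6 of ring B (the cyclohexadienone), then ring B at C2–C3 and at C5–C6. This leaves a 2-methyl-2-prenylmalonyl unit (C3, C4, C5), heptane-2,4-dione (C6, C1, C2 and the butanoyl group) and an aryl aldehyde (ring A with the bridge carbon).
2. Enabling feature: C3 of ring B is a carboxyl-level carbon on the quaternary C4, and C2 lies between the C1 ketone and the butanoyl C=O. Ring B is therefore the Claisen-closed form of a 3,5,7-triketo ester, and because C4 has no hydrogen no aldol closure can compete.
3. Forward: chiral malonate → half acid → acyl imidazole; one-pot C-acylation of the dione dianion (C5–C6) and ring closure (C2–C3) gives ring B; ring A is made from 2,4,6-trihydroxybenzaldehyde; the halves are joined last by reductive alkylation.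
4. Stereochemistry: C4 is set by asymmetric phase-transfer prenylation of a methylmalonate with two different esters. The order in which the two carboxyl groups are used decides on which side of C4 the butanoyl group ends up, so the (S) malonate becomes the (R) centre of the target.
5. Ring A regiochemistry comes from symmetry: 2,6-dihydroxy-4-methoxybenzaldehyde has two equivalent open positions, and its aldehyde carbon becomes the bridge.

Key step: step 6

Assumption: in step 3 the (S,S)-catalyst is taken to give (S)-6; the sense of induction is to be confirmed on the first batch, and the (R,R)-catalyst is used instead if it proves opposite.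

Remark: 12, 17 and 18 are drawn as one enol tautomer each. The descriptor of the quaternary carbon changes along the route only through priority changes; its spatial arrangement stays the same.

**Route**

Step 1
Reactants: 1 2,2,5-trimethyl-1,3-dioxane-4,6-dione
Product: 2 3-(tert-butoxy)-2-methyl-3-oxopropanoic acid (racemic)
Conditions: t-BuOH, reflux
Reagents that add atoms: tert-butanol, CC(C)(C)O
Why: Alcoholysis of the Meldrum's acid, in which tert-butanol opens the cyclic acylal at one carbonyl and acetone is lost, should give the malonic half-ester directly.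

Step 2
Reactants: 2 3-(tert-butoxy)-2-methyl-3-oxopropanoic acid; 3 2,2-diphenylethanol
Product: 4 tert-butyl 2,2-diphenylethyl 2-methylpropanedioate (racemic)
Conditions: DCC, DMAP (cat.), CH2Cl2, 0 °C → rt
Reagents that add atoms: none
Why: Steglich esterification (carbodiimide activation, DMAP acyl transfer) should join the acid to the primary alcohol under neutral conditions that leave the tert-butyl ester intact.

Step 3
Reactants: 4 tert-butyl 2,2-diphenylethyl 2-methylpropanedioate; 5 1-bromo-3-methylbut-2-ene
Product: 6 tert-butyl 2,2-diphenylethyl (S)-2-methyl-2-(3-methylbut-2-en-1-yl)propanedioate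
Conditions: (S,S)-3,4,5-trifluorophenyl-NAS bromide (N-spiro bis-binaphthyl ammonium bromide, 5 mol %), 50% aq KOH, toluene, −40 °C
Reagents that add atoms: none
Why: In this asymmetric phase-transfer alkylation the chiral ammonium cation pairs with the malonate enolate, whose two ester groups of very different size define its orientation in the ion pair, and SN2 attack on the primary carbon of prenyl bromide from the open face should set the quaternary centre as (S).

Step 4
Reactants: 6 tert-butyl 2,2-diphenylethyl (S)-2-methyl-2-(3-methylbut-2-en-1-yl)propanedioate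
Product: 8 (R)-2-[(2,2-diphenylethoxy)carbonyl]-2,5-dimethylhex-4-enoic acid, via trimethylsilyl ester 7 (not isolated)
Conditions: TMSOTf, 2,6-lutidine, CH2Cl2, 0 °C; then H2O
Reagents that add atoms: none
Why: Silyl triflate-mediated tert-butyl ester cleavage (O-silylation, loss of the tert-butyl cation as 2-methylpropene, hydrolysis of the silyl ester on work-up) should be selective over the primary ester and, being buffered, should spare the acid-sensitive prenyl group, while the quaternary centre is not touched.

Step 5
Reactants: 8 (R)-2-[(2,2-diphenylethoxy)carbonyl]-2,5-dimethylhex-4-enoic acid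
Product: 9 2,2-diphenylethyl (R)-2-(1H-imidazole-1-carbonyl)-2,5-dimethylhex-4-enoate
Conditions: CDI, THF, rt
Reagents that add atoms: 1,1'-carbonyldiimidazole, O=C(n1ccnc1)n1ccnc1
Why: Acyl imidazole formation with CDI (mixed anhydride, loss of CO2) should activate only the free carboxyl group, and the acid has no α-hydrogen through which it could epimerise or form a ketene.

Step 6
Reactants: 9 2,2-diphenylethyl (R)-2-(1H-imidazole-1-carbonyl)-2,5-dimethylhex-4-enoate; 10 heptane-2,4-dione
Product: 12 (R)-2-butanoyl-3,5-dihydroxy-4-methyl-4-(3-methylbut-2-en-1-yl)cyclohexa-2,5-dien-1-one, via triketo ester 11 (not isolated)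
Conditions: 10 (3 equiv), LiN(iPr)2 (6 equiv), THF, −78 → 0 °C; then 9, −78 °C → rt → 45 °C; 1 M aq HCl, 0 °C
Reagents that add atoms: none
Why: The dianion of 10, formed by kinetic second deprotonation at the methyl group, should attack the acyl imidazole of 9 through its terminal carbon to give the bis-enolate of triketo ester 11, and on warming the carbon of 11 between the C5 and C7 ketones should attack the ester carbonyl and expel 2,2-diphenylethoxide, an intramolecular Claisen (Dieckmann) condensation that forms the C2–C3 bond of ring B. The closest known reaction types are the Claisen-mode cyclisation of 3,5,7-triketo esters to acylphloroglucinols and the double Claisen condensation of dialkylmalonates with ketones to 4,4-dialkylcyclohexane-1,3,5-triones. Ring B closes in a 6-(enolexo)-exo-trig mode, helped by the quaternary carbon (Thorpe–Ingold effect) and driven by formation of the strongly stabilised trione enolate. No new stereocentre is formed: the quaternary carbon keeps the arrangement set in step 3, and because the former tert-butyl carboxyl carbon becomes C5 and the former diphenylethyl carboxyl carbon becomes C3, the centre is (R) in 12. The step needs attack of the dianion at the acyl imidazole and not at the ester (secured by the much higher reactivity of the acyl imidazole at −78 °C; the reverse order would give the enantiomer), deprotonation of 10 at methyl and not at methylene (kinetic preference), and Claisen instead of aldol closure (the ester α-carbon is quaternary and cannot act as a nucleophile).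

Step 7
Reactants: 13 2,4,6-trihydroxybenzaldehyde
Product: 14 2,6-dihydroxy-4-methoxybenzaldehyde
Conditions: (CH3O)2SO2 (1.0 equiv), K2CO3 (1.0 equiv), acetone, rt
Reagents that add atoms: dimethyl sulfate, COS(=O)(=O)OC
Why: In this phenol O-methylation (Williamson type) the 4-hydroxyl, para to the formyl group and free, is the most acidic, whereas the 2- and 6-hydroxyls are held in hydrogen bonds to the aldehyde, so one equivalent of base should direct methylation to O-4 and keep the mirror symmetry of the ring.

Step 8
Reactants: 14 2,6-dihydroxy-4-methoxybenzaldehyde; 15 hexanoyl chloride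
Product: 16 3-hexanoyl-2,6-dihydroxy-4-methoxybenzaldehyde
Conditions: TiCl4, ClCH2CH2Cl, 0 → 60 °C; then aq HCl
Reagents that add atoms: none
Why: In this Friedel–Crafts acylation the two open ring positions of 14 are equivalent by the mirror plane through C1 and C4, so C-acylation can give only one regioisomer, and the second carbonyl group deactivates the ring against double acylation.

Step 9
Reactants: 12 (R)-2-butanoyl-3,5-dihydroxy-4-methyl-4-(3-methylbut-2-en-1-yl)cyclohexa-2,5-dien-1-one; 16 3-hexanoyl-2,6-dihydroxy-4-methoxybenzaldehyde
Product: 18 (R)-2-butanoyl-6-[(3-hexanoyl-2,6-dihydroxy-4-methoxyphenyl)methyl]-3,5-dihydroxy-4-methyl-4-(3-methylbut-2-en-1-yl)cyclohexa-2,5-dien-1-one, via alkylidene trione 17 (not isolated)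
Conditions: L-proline (20 mol %), diethyl 2,6-dimethyl-1,4-dihydropyridine-3,5-dicarboxylate (Hantzsch ester, 1.2 equiv), CH2Cl2, rt
Reagents that add atoms: none
Why: In this three-component reductive alkylation (Knoevenagel condensation, then transfer hydrogenation) the only C–H carbon of trione 12 (C6) should condense with the aldehyde through its proline iminium ion to alkylidene trione 17, which takes up hydride at the benzylic carbon; because the bridge carbon is the formyl carbon of 16, the new bond can lie only between the two hydroxyl groups of ring A, no stereocentre is formed, and the quaternary centre, the prenyl group and the ketones are inert to the dihydropyridine.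

**Compound list**

1 | 2,2,5-trimethyl-1,3-dioxane-4,6-dione | CC1C(=O)OC(C)(C)OC1=O | starting material
2 | 3-(tert-butoxy)-2-methyl-3-oxopropanoic acid (racemic, labile methine) | CC(C(=O)O)C(=O)OC(C)(C)C | intermediate
3 | 2,2-diphenylethanol | OCC(c1ccccc1)c1ccccc1 | starting material
4 | tert-butyl 2,2-diphenylethyl 2-methylpropanedioate (racemic, labile methine) | CC(C(=O)OCC(c1ccccc1)c1ccccc1)C(=O)OC(C)(C)C | intermediate
5 | 1-bromo-3-methylbut-2-ene (prenyl bromide) | CC(C)=CCBr | starting material
6 | tert-butyl 2,2-diphenylethyl (S)-2-methyl-2-(3-methylbut-2-en-1-yl)propanedioate | CC(C)=CC[C@](C)(C(=O)OC(C)(C)C)C(=O)OCC(c1ccccc1)c1ccccc1 | intermediate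
7 | 2,2-diphenylethyl trimethylsilyl (S)-2-methyl-2-(3-methylbut-2-en-1-yl)propanedioate | CC(C)=CC[C@](C)(C(=O)O[Si](C)(C)C)C(=O)OCC(c1ccccc1)c1ccccc1 | intermediate (not isolated)
8 | (R)-2-[(2,2-diphenylethoxy)carbonyl]-2,5-dimethylhex-4-enoic acid | CC(C)=CC[C@](C)(C(=O)O)C(=O)OCC(c1ccccc1)c1ccccc1 | intermediate
9 | 2,2-diphenylethyl (R)-2-(1H-imidazole-1-carbonyl)-2,5-dimethylhex-4-enoate | CC(C)=CC[C@](C)(C(=O)n1ccnc1)C(=O)OCC(c1ccccc1)c1ccccc1 | intermediate
10 | heptane-2,4-dione | CCCC(=O)CC(C)=O | starting material
11 | 2,2-diphenylethyl (R)-2-methyl-2-(3-methylbut-2-en-1-yl)-3,5,7-trioxodecanoate | CC(C)=CC[C@](C)(C(=O)CC(=O)CC(=O)CCC)C(=O)OCC(c1ccccc1)c1ccccc1 | intermediate (not isolated)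
12 | (R)-2-butanoyl-3,5-dihydroxy-4-methyl-4-(3-methylbut-2-en-1-yl)cyclohexa-2,5-dien-1-one | CCCC(=O)C1=C(O)[C@](C)(CC=C(C)C)C(O)=CC1=O | intermediate
13 | 2,4,6-trihydroxybenzaldehyde | O=Cc1c(O)cc(O)cc1O | starting material
14 | 2,6-dihydroxy-4-methoxybenzaldehyde | COc1cc(O)c(C=O)c(O)c1 | intermediate
15 | hexanoyl chloride | CCCCCC(=O)Cl | starting material
16 | 3-hexanoyl-2,6-dihydroxy-4-methoxybenzaldehyde | CCCCCC(=O)c1c(OC)cc(O)c(C=O)c1O | intermediate
17 | (S)-2-butanoyl-6-[(3-hexanoyl-2,6-dihydroxy-4-methoxyphenyl)methylidene]-3-hydroxy-4-methyl-4-(3-methylbut-2-en-1-yl)cyclohex-2-ene-1,5-dione (alkene geometry not defined; same spatial arrangement at C4 as in 12) | CCCCCC(=O)c1c(OC)cc(O)c(C=C2C(=O)[C@@](C)(CC=C(C)C)C(O)=C(C(=O)CCC)C2=O)c1O | intermediate (not isolated)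
18 | (R)-2-butanoyl-6-[(3-hexanoyl-2,6-dihydroxy-4-methoxyphenyl)methyl]-3,5-dihydroxy-4-methyl-4-(3-methylbut-2-en-1-yl)cyclohexa-2,5-dien-1-one | CCCCCC(=O)c1c(OC)cc(O)c(CC2=C(O)[C@@](C)(CC=C(C)C)C(O)=C(C(=O)CCC)C2=O)c1O | target

**Count**

Total: 9 steps. Longest linear sequence: 7 steps (steps 1 to 6 and step 9).

**Steps most likely to fail**

Step 6. Closure of the lithium bis-enolate onto the hindered alkyl ester may be slow, so that intermolecular acylation by the excess dianion and attack at the wrong carbonyl group compete and erode both conversion and enantiomeric purity. The fallback changes the acceptor from an alkyl ester to a thioester and makes the two C–C bonds in separate operations. It sets out from 6 and rejoins the route at 12. The 2,2-diphenylethyl ester of 6 is saponified selectively (1 M KOH, MeOH) to (S)-2-(tert-butoxycarbonyl)-2,5-dimethylhex-4-enoic acid F1, which is coupled with ethanethiol (DCC, DMAP) to tert-butyl (R)-2-[(ethylsulfanyl)carbonyl]-2,5-dimethylhex-4-enoate F2. Cleavage of the tert-butyl ester as in step 4, through trimethylsilyl (R)-2-[(ethylsulfanyl)carbonyl]-2,5-dimethylhex-4-enoate F3 (not isolated), gives (R)-2-[(ethylsulfanyl)carbonyl]-2,5-dimethylhex-4-enoic acid F4, and CDI converts it into S-ethyl (R)-2-(1H-imidazole-1-carbonyl)-2,5-dimethylhex-4-enethioate F5. Acylation of the dianion of 10 at −78 °C, where the acyl imidazole should react before the thioester, followed by a cold quench gives S-ethyl (R)-2-methyl-2-(3-methylbut-2-en-1-yl)-3,5,7-trioxodecanethioate F6. F6 is then closed with a mild base (DBU, THF) by thioester Claisen condensation to 12. The carboxyl carbons keep the same roles as in the main route, so the configuration is unchanged.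

Step 9. Condensation of the strongly hydrogen-bonded, electron-rich aldehyde with the trione may stall, or the alkylidene intermediate may be captured by a second trione molecule before hydride transfer. The fallback forms the bridge through an ortho-quinone methide instead. It sets out from 16 and rejoins the route at 18. Reductive amination of 16 with morpholine (NaBH(OAc)3, ClCH2CH2Cl) gives the Mannich base 1-[2,4-dihydroxy-6-methoxy-3-(morpholin-4-ylmethyl)phenyl]hexan-1-one F7. Heating F7 with 12 (toluene, 90 °C) should expel morpholine to give 4-hexanoyl-5-hydroxy-3-methoxy-6-methylidenecyclohexa-2,4-dien-1-one F8 (not isolated), which is captured at C6 of 12 by conjugate addition to give 18.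

Step 8. The formyl group deactivates the ring, so C-acylation may be slow, and cleavage of the methyl ether next to the new ketone or loss of the formyl group may take over under the Lewis acid. The fallback introduces the ketone by directed metalation instead of electrophilic substitution. It sets out from 14 and rejoins the route at 16. Both phenols of 14 are protected (MOMCl, iPr2NEt, CH2Cl2) to give 4-methoxy-2,6-bis(methoxymethoxy)benzaldehyde F9. The aldehyde is masked in the flask as its α-amino alkoxide (LiN(CH3)CH2CH2N(CH3)2, THF, −20 °C), n-BuLi lithiates the position between the methoxymethoxy and methoxy groups (the two open positions are again equivalent), and N-methoxy-N-methylhexanamide gives after aqueous work-up 3-hexanoyl-4-methoxy-2,6-bis(methoxymethoxy)benzaldehyde F10. HCl in MeOH removes both methoxymethyl groups to give 16.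

**Further compounds**

F1 | step 6 | (S)-2-(tert-butoxycarbonyl)-2,5-dimethylhex-4-enoic acid | CC(C)=CC[C@](C)(C(=O)OC(C)(C)C)C(=O)O
F2 | step 6 | tert-butyl (R)-2-[(ethylsulfanyl)carbonyl]-2,5-dimethylhex-4-enoate | CC(C)=CC[C@](C)(C(=O)OC(C)(C)C)C(=O)SCC
F3 | step 6 | trimethylsilyl (R)-2-[(ethylsulfanyl)carbonyl]-2,5-dimethylhex-4-enoate | CC(C)=CC[C@](C)(C(=O)O[Si](C)(C)C)C(=O)SCC
F4 | step 6 | (R)-2-[(ethylsulfanyl)carbonyl]-2,5-dimethylhex-4-enoic acid | CC(C)=CC[C@](C)(C(=O)O)C(=O)SCC
F5 | step 6 | S-ethyl (R)-2-(1H-imidazole-1-carbonyl)-2,5-dimethylhex-4-enethioate | CC(C)=CC[C@](C)(C(=O)n1ccnc1)C(=O)SCC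
F6 | step 6 | S-ethyl (R)-2-methyl-2-(3-methylbut-2-en-1-yl)-3,5,7-trioxodecanethioate | CC(C)=CC[C@](C)(C(=O)CC(=O)CC(=O)CCC)C(=O)SCC
F7 | step 9 | 1-[2,4-dihydroxy-6-methoxy-3-(morpholin-4-ylmethyl)phenyl]hexan-1-one | CCCCCC(=O)c1c(OC)cc(O)c(CN2CCOCC2)c1O
F8 | step 9 | 4-hexanoyl-5-hydroxy-3-methoxy-6-methylidenecyclohexa-2,4-dien-1-one | CCCCCC(=O)C1=C(O)C(=C)C(=O)C=C1OC
F9 | step 8 | 4-methoxy-2,6-bis(methoxymethoxy)benzaldehyde | COCOc1cc(OC)cc(OCOC)c1C=O
F10 | step 8 | 3-hexanoyl-4-methoxy-2,6-bis(methoxymethoxy)benzaldehyde | CCCCCC(=O)c1c(OC)cc(OCOC)c(C=O)c1OCOC
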